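**Retrosynthetic overview**
1. The two exocyclic Z-alkenes are cut to a C4 bis-phosphonium linchpin and two mirror-image 2-silyloxy-cyclohexanones, joined by two successive Z-selective Wittig reactions.
2. Each cyclohexanone comes from a semipinacol ring contraction (seven- to six-membered) of an anti-2,3-epoxy silyl ether of a cycloheptanone, which sets the quaternary carbon and the carbinol carbon together.
3. The contraction is run on the racemic epoxide as a catalyst-controlled kinetic resolution, once with each enantiomer of the catalyst, so that one racemate supplies both enantiomeric halves.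
4. The epoxide comes from a 4-silyloxy-cyclohept-2-enone (nucleophilic epoxidation), and the cycloheptenone from ring-closing metathesis of an acyclic hydroxy dienone built from glutaric anhydride and three small organometallics.
5. Ring order: cycloheptenone (metathesis), oxirane, cyclohexane (contraction); the two cyclohexanes are linked last.

**Assumptions**
- The two halves of the given SMILES carry mirror-image descriptors (1R,2S and 1'S,2'R) and both alkenes are Z, so the target is the meso, achiral stereoisomer. "Single enantiomer" is read as "this single stereoisomer"; both enantiomers of the half-unit are therefore needed 1:1.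
- The catalyst enantiomer that converts the (1S,6S,7R) epoxide faster is fixed in a first screen; step 6 is written for it and step 7 for its mirror image.
- Steps 6 and 7 are run on equal portions of the racemic epoxide to the same conversion. The unreacted epoxide of the two runs, pooled, is racemic again and is returned to both steps.

**Route**

Step 1
Reactants: 1 glutaric anhydride; 2 isopropenylmagnesium bromide CH2=C(CH3)MgBr; 3 prenyl chloride
Product: 7 rac-6-(3-methylbut-2-en-1-yl)-6-(prop-1-en-2-yl)oxan-2-one, via bromomagnesium keto carboxylate 4 (not isolated), via prenylbarium chloride 5 (not isolated), via hydroxy acid 6 (not isolated)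
Conditions: 2 (1.0 equiv) added to 1, THF, −78 °C; then transferred into 5 (made in a second flask from 3, BaI2, Li, biphenyl, THF, −78 °C), −78 °C; 1 M HCl; PPTS (cat.), toluene, 50 °C
Reagents that add atoms: none
Why: Grignard mono-acylation by the cyclic anhydride gives the keto carboxylate, the allylbarium reagent (Yamamoto α-selective allylation) then adds 1,2 through its CH2 terminus, and the tertiary δ-hydroxy acid lactonises on acidification; the new stereocentre forms as the racemate.

Step 2
Reactants: 7 rac-6-(3-methylbut-2-en-1-yl)-6-(prop-1-en-2-yl)oxan-2-one; 8 vinylmagnesium bromide CH2=CHMgBr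
Product: 9 rac-7-hydroxy-10-methyl-7-(prop-1-en-2-yl)undeca-1,9-dien-3-one
Conditions: CH2=CHMgBr (1.1 equiv), THF, −78 °C; AcOH, −78 °C
Reagents that add atoms: none
Why: Mono-addition of a Grignard reagent to a δ-lactone, in which the magnesium lactolate survives at −78 °C and opens only on protonation to the vinyl ketone and the tertiary alcohol (in equilibrium with its cyclic hemiketal).

Step 3
Reactants: 9 rac-7-hydroxy-10-methyl-7-(prop-1-en-2-yl)undeca-1,9-dien-3-one
Product: 10 rac-4-hydroxy-3-methyl-4-(3-methylbut-2-en-1-yl)cyclohept-2-en-1-one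
Conditions: second-generation Hoveyda–Grubbs catalyst RuCl2(H2IMes)(=CH-C6H4-2-OiPr) (5 mol%), toluene (5 mM), 80 °C
Reagents that add atoms: none
Why: Ring-closing metathesis between the vinyl ketone and the isopropenyl group closes the seven-membered enone; the prenyl alkene cannot close a favourable ring and the allylic hydroxyl helps the ruthenium carbene engage the hindered alkene.

Step 4
Reactants: 10 rac-4-hydroxy-3-methyl-4-(3-methylbut-2-en-1-yl)cyclohept-2-en-1-one
Product: 11 rac-3-methyl-4-(3-methylbut-2-en-1-yl)-4-(triethylsilyloxy)cyclohept-2-en-1-one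
Conditions: Et3SiOTf (1.3 equiv), 2,6-lutidine, CH2Cl2, −78 to 0 °C
Reagents that add atoms: triethylsilyl trifluoromethanesulfonate, CC[Si](CC)(CC)OS(=O)(=O)C(F)(F)F
Why: Standard silyl-triflate silylation of a tertiary alcohol; this one silyl group later steers the epoxidation, carries the semipinacol shift and blocks retro-aldol cleavage during the Wittig steps.

Step 5
Reactants: 11 rac-3-methyl-4-(3-methylbut-2-en-1-yl)-4-(triethylsilyloxy)cyclohept-2-en-1-one
Product: 12 rac-(1S,6S,7R)-7-methyl-6-(3-methylbut-2-en-1-yl)-6-(triethylsilyloxy)-8-oxabicyclo[5.1.0]octan-2-one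
Conditions: t-BuOOH, benzyltrimethylammonium hydroxide (0.3 equiv), THF, 0 °C to rt
Reagents that add atoms: tert-butyl hydroperoxide, CC(C)(C)OO
Why: Weitz–Scheffer nucleophilic epoxidation, in which the peroxide anion adds to the β-carbon anti to the pseudo-axial C–OSiEt3 bond (Felkin–Anh-type control, as for γ-silyloxy enones) and the enolate closes the oxirane, so the epoxide is trans to the silyloxy group and cis to the prenyl group; the electron-rich prenyl alkene is inert to the nucleophilic oxidant.

Step 6
Reactants: 12 rac-(1S,6S,7R)-7-methyl-6-(3-methylbut-2-en-1-yl)-6-(triethylsilyloxy)-8-oxabicyclo[5.1.0]octan-2-one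
Product: 13 (2S,3S)-3-methyl-3-(4-methylpent-3-enoyl)-2-(triethylsilyloxy)cyclohexan-1-one
Conditions: imidodiphosphorimidate Brønsted acid (IDPi, 2 mol%, the enantiomer that gives (2S,3S)-13), allyltriethylsilane (5 mol%), toluene, −78 °C, to about 40% conversion; Et3N; chromatography
Reagents that add atoms: none
Why: Proposed new method: a chiral silylium imidodiphosphorimidate ion pair (Et3Si+ IDPi−, formed from the acid and the allylsilane) silylates the epoxide oxygen, the C7–O bond at the tertiary β-carbon of the epoxy ketone breaks with concerted anti 1,2-shift of ring carbon C5 from C6 to C7 (inversion at the methyl-bearing carbon, retention at the carbinol carbon, hence silyloxy cis to the acyl group), the silyloxocarbenium ion returns Et3Si+ to the anion, and the confined chiral anion distinguishes the two enantiomeric silyloxonium ions so that only the (1S,6S,7R) epoxide of the racemate contracts; the prenyl group is syn to the epoxide oxygen and cannot migrate; the closest known chemistry is the silyl-triflate-catalysed Suzuki–Tsuchihashi semipinacol rearrangement of 2,3-epoxy silyl ethers, together with silylium–IDPi catalysis and chiral-acid-catalysed asymmetric semipinacol shifts, but an enantiomer-selecting ring contraction of this kind is not known.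

Step 7
Reactants: 12 rac-(1S,6S,7R)-7-methyl-6-(3-methylbut-2-en-1-yl)-6-(triethylsilyloxy)-8-oxabicyclo[5.1.0]octan-2-one
Product: 14 (2R,3R)-3-methyl-3-(4-methylpent-3-enoyl)-2-(triethylsilyloxy)cyclohexan-1-one
Conditions: imidodiphosphorimidate Brønsted acid (IDPi, 2 mol%, the enantiomer that gives (2R,3R)-14), allyltriethylsilane (5 mol%), toluene, −78 °C, to about 40% conversion; Et3N; chromatography
Reagents that add atoms: none
Why: Proposed new method: the same silylium–IDPi enantiomer-selecting semipinacol ring contraction run with the mirror-image catalyst, which by symmetry selects the (1R,6R,7S) epoxide of the racemate with the same rate ratio and contracts it by the same stereospecific anti shift with silyl transfer to the mirror-image ketone; the closest known reaction type is again the silyl-triflate-catalysed Suzuki–Tsuchihashi rearrangement of 2,3-epoxy silyl ethers.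

Step 8
Reactants: 15 1,4-dibromobutane
Product: 16 butane-1,4-diylbis(triphenylphosphonium) dibromide
Conditions: PPh3 (2.2 equiv), DMF, 150 °C
Reagents that add atoms: triphenylphosphine, c1ccccc1P(c1ccccc1)c1ccccc1
Why: Double SN2 quaternisation of triphenylphosphine by the primary dibromide.

Step 9
Reactants: 13 (2S,3S)-3-methyl-3-(4-methylpent-3-enoyl)-2-(triethylsilyloxy)cyclohexan-1-one; 16 butane-1,4-diylbis(triphenylphosphonium) dibromide
Product: 18 {(4Z)-4-[(2R,3S)-3-methyl-3-(4-methylpent-3-enoyl)-2-(triethylsilyloxy)cyclohexylidene]butyl}triphenylphosphonium bromide, via ylide phosphonium bromide 17 (not isolated)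
Conditions: 16 (3.0 equiv), KN(SiMe3)2 (2.5 equiv), THF/DMPU 5:1, −20 °C; 13 (1.0 equiv), −40 to 0 °C; pH 7 phosphate buffer
Reagents that add atoms: none
Why: Wittig olefination of an α-silyloxy ketone by the non-stabilised ylide end of the mono-deprotonated bis-salt gives the phosphonium salt directly, and because the dicationic salt is more acidic than the monocationic product the excess of 16 buffers the mixture against a second ylide and a second olefination; the ylide chain goes cis to the oxygen-bearing carbon (Z, Still-type α-alkoxy-ketone selectivity), the hindered acyl ketone on the quaternary carbon does not react, and no stereocentre is touched (the C2 descriptor changes only through CIP priorities).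

Step 10
Reactants: 18 {(4Z)-4-[(2R,3S)-3-methyl-3-(4-methylpent-3-enoyl)-2-(triethylsilyloxy)cyclohexylidene]butyl}triphenylphosphonium bromide; 14 (2R,3R)-3-methyl-3-(4-methylpent-3-enoyl)-2-(triethylsilyloxy)cyclohexan-1-one
Product: 20 (1R,2S,3Z,1'S,2'R,3'Z)-3,3'-(butane-1,4-diylidene)bis[1-methyl-1-(4-methylpent-3-enoyl)-2-(triethylsilyloxy)cyclohexane], via ylide 19 (not isolated)
Conditions: KN(SiMe3)2 (1.0 equiv), THF/DMPU 5:1, −78 °C, 5 min; 14 (1.1 equiv), −78 to 0 °C; pH 7 phosphate buffer
Reagents that add atoms: none
Why: Fast kinetic deprotonation of the phosphonium salt gives the ylide, and a second Z-selective α-silyloxy-ketone Wittig reaction joins the two mirror-image halves, so the meso arrangement is fixed by construction because each half comes from a different enantiomer.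

Step 11
Reactants: 20 (1R,2S,3Z,1'S,2'R,3'Z)-3,3'-(butane-1,4-diylidene)bis[1-methyl-1-(4-methylpent-3-enoyl)-2-(triethylsilyloxy)cyclohexane]
Product: 21 (1R,2S,3Z,1'S,2'R,3'Z)-3,3'-(butane-1,4-diylidene)bis[2-hydroxy-1-methyl-1-(4-methylpent-3-enoyl)cyclohexane] (target)
Conditions: HF·pyridine, pyridine, THF, 0 °C to rt
Reagents that add atoms: none
Why: Buffered fluoride desilylation removes both silyl ethers without base, which avoids retro-aldol cleavage of the β-hydroxy ketones and conjugation of the β,γ-unsaturated ketones.

**Compound list**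
1 | glutaric anhydride (oxane-2,6-dione) | O=C1CCCC(=O)O1 | starting material
2 | isopropenylmagnesium bromide | CC(=C)[Mg]Br | starting material
3 | prenyl chloride (1-chloro-3-methylbut-2-ene) | CC(C)=CCCl | starting material
4 | bromomagnesium 6-methyl-5-oxohept-6-enoate | CC(=C)C(=O)CCCC(=O)[O-].[Mg+2].[Br-] | intermediate
5 | prenylbarium chloride | CC(C)=CC[Ba]Cl | intermediate
6 | rac-5-hydroxy-8-methyl-5-(prop-1-en-2-yl)non-7-enoic acid | CC(C)=CCC(O)(CCCC(=O)O)C(C)=C | intermediate
7 | rac-6-(3-methylbut-2-en-1-yl)-6-(prop-1-en-2-yl)oxan-2-one | CC(C)=CCC1(C(C)=C)CCCC(=O)O1 | intermediate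
8 | vinylmagnesium bromide | C=C[Mg]Br | starting material
9 | rac-7-hydroxy-10-methyl-7-(prop-1-en-2-yl)undeca-1,9-dien-3-one | C=CC(=O)CCCC(O)(CC=C(C)C)C(C)=C | intermediate
10 | rac-4-hydroxy-3-methyl-4-(3-methylbut-2-en-1-yl)cyclohept-2-en-1-one | O=C1C=C(C)C(O)(CC=C(C)C)CCC1 | intermediate
11 | rac-3-methyl-4-(3-methylbut-2-en-1-yl)-4-(triethylsilyloxy)cyclohept-2-en-1-one | O=C1C=C(C)C(O[Si](CC)(CC)CC)(CC=C(C)C)CCC1 | intermediate
12 | rac-(1S,6S,7R)-7-methyl-6-(3-methylbut-2-en-1-yl)-6-(triethylsilyloxy)-8-oxabicyclo[5.1.0]octan-2-one (racemate; the (1S,6S,7R) enantiomer is drawn) | O=C1CCC[C@](O[Si](CC)(CC)CC)(CC=C(C)C)[C@]2(C)O[C@H]12 | intermediate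
13 | (2S,3S)-3-methyl-3-(4-methylpent-3-enoyl)-2-(triethylsilyloxy)cyclohexan-1-one | O=C1CCC[C@](C)(C(=O)CC=C(C)C)[C@@H]1O[Si](CC)(CC)CC | intermediate
14 | (2R,3R)-3-methyl-3-(4-methylpent-3-enoyl)-2-(triethylsilyloxy)cyclohexan-1-one | O=C1CCC[C@@](C)(C(=O)CC=C(C)C)[C@H]1O[Si](CC)(CC)CC | intermediate
15 | 1,4-dibromobutane | BrCCCCBr | starting material
16 | butane-1,4-diylbis(triphenylphosphonium) dibromide | [Br-].[Br-].c1ccccc1[P+](c1ccccc1)(c1ccccc1)CCCC[P+](c1ccccc1)(c1ccccc1)c1ccccc1 | intermediate
17 | triphenyl[4-(triphenyl-λ5-phosphanylidene)butyl]phosphonium bromide (mono-ylide of 16) | [Br-].c1ccccc1[P+](c1ccccc1)(c1ccccc1)CCCC=P(c1ccccc1)(c1ccccc1)c1ccccc1 | intermediate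
18 | {(4Z)-4-[(2R,3S)-3-methyl-3-(4-methylpent-3-enoyl)-2-(triethylsilyloxy)cyclohexylidene]butyl}triphenylphosphonium bromide | [Br-].c1ccccc1[P+](c1ccccc1)(c1ccccc1)CCC/C=C2/CCC[C@](C)(C(=O)CC=C(C)C)[C@@H]2O[Si](CC)(CC)CC | intermediate
19 | 4-methyl-1-{(1S,2R,3Z)-1-methyl-2-(triethylsilyloxy)-3-[4-(triphenyl-λ5-phosphanylidene)butylidene]cyclohexyl}pent-3-en-1-one | c1ccccc1P(c1ccccc1)(c1ccccc1)=CCC/C=C2/CCC[C@](C)(C(=O)CC=C(C)C)[C@@H]2O[Si](CC)(CC)CC | intermediate
20 | (1R,2S,3Z,1'S,2'R,3'Z)-3,3'-(butane-1,4-diylidene)bis[1-methyl-1-(4-methylpent-3-enoyl)-2-(triethylsilyloxy)cyclohexane] (meso) | CC(C)=CCC(=O)[C@]1(C)CCC/C(=C/CC/C=C2/CCC[C@](C)(C(=O)CC=C(C)C)[C@@H]2O[Si](CC)(CC)CC)[C@@H]1O[Si](CC)(CC)CC | intermediate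
21 | (1R,2S,3Z,1'S,2'R,3'Z)-3,3'-(butane-1,4-diylidene)bis[2-hydroxy-1-methyl-1-(4-methylpent-3-enoyl)cyclohexane] (meso; CNP0297042.2) | CC(C)=CCC(=O)[C@]1(C)CCC/C(=C/CC/C=C2/CCC[C@](C)(C(=O)CC=C(C)C)[C@@H]2O)[C@@H]1O | target

**Step count and risks**

Total steps: 11. Longest linear sequence: 9 (steps 1–6, 9, 10, 11).

The three steps most likely to fail:

Step 5 (facial selectivity of the epoxidation). The anti outcome is argued from γ-silyloxy-enone precedent, not demonstrated on this tertiary, β-methyl-substituted cycloheptenone. If the epoxide forms syn to the silyloxy group, the prenyl group is placed anti to the epoxide and would migrate in place of the ring carbon. The fallback sets out from 11 and comes back at 12. NaBH4/CeCl3·7H2O in MeOH at −40 °C reduces the enone; the 1,4-trans allylic alcohol rel-(1R,4S)-3-methyl-4-(3-methylbut-2-en-1-yl)-4-(triethylsilyloxy)cyclohept-2-en-1-ol F1 is separated, and the cis isomer is reoxidised with MnO2 and recycled. VO(acac)2/t-BuOOH then delivers oxygen from the hydroxyl face, which is the face anti to the silyloxy group, giving rel-(1R,2R,6S,7R)-7-methyl-6-(3-methylbut-2-en-1-yl)-6-(triethylsilyloxy)-8-oxabicyclo[5.1.0]octan-2-ol F2. Dess–Martin periodinane oxidises F2 to 12.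

Step 6 (the proposed enantiomer-selecting ring contraction; step 7 is the same reaction with the mirror-image catalyst and shares this risk and this fallback). The selectivity factor may be too low to give the ketones in high enantiomeric purity even at 40% conversion, in which case the minor enantiomer would surface after step 10 as a C2-symmetric diastereomer of 20. A 1,2-acyl shift of the ring carbonyl carbon could also compete with the ring-carbon shift. The fallback sets out from 12 and comes back at 13 and 14, using known chemistry only. Et3SiOTf (10 mol%) in CH2Cl2 at −78 °C rearranges all of racemic 12 to rac-3-methyl-3-(4-methylpent-3-enoyl)-2-(triethylsilyloxy)cyclohexan-1-one F3. F3 is resolved by preparative supercritical-fluid chromatography on an amylose tris(3,5-dimethylphenylcarbamate) phase into 13 and 14, both of which are used.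

Step 9 (first Wittig reaction). Risks are disproportionation of the mono-ylide to a bis-ylide and hence a second olefination, separation of 18 from the excess of 16, Z-selectivity on a hindered cyclic ketone, and enolisation of the ketone (epimerisation at the silyloxy carbon or conjugation of the β,γ-unsaturated ketone) by the basic ylide. The fallback sets out from 13 and comes back at 18, replacing the symmetrical bis-salt by an unsymmetrical C4 reagent. Tetrahydrofuran is opened with Ph3P·HBr to (4-hydroxybutyl)triphenylphosphonium bromide F4. Its oxido-ylide (2 equiv KN(SiMe3)2, THF, −78 °C) olefinates 13 to 1-[(1S,2R,3Z)-3-(4-hydroxybutylidene)-1-methyl-2-(triethylsilyloxy)cyclohexyl]-4-methylpent-3-en-1-one F5, from which any E isomer can be removed by chromatography at this neutral stage. CBr4/PPh3 converts F5 to 1-[(1S,2R,3Z)-3-(4-bromobutylidene)-1-methyl-2-(triethylsilyloxy)cyclohexyl]-4-methylpent-3-en-1-one F6, and PPh3 in MeCN at 80 °C gives 18.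

**Further compounds**
F1 | step 5 | rel-(1R,4S)-3-methyl-4-(3-methylbut-2-en-1-yl)-4-(triethylsilyloxy)cyclohept-2-en-1-ol (racemate; one enantiomer drawn) | O[C@@H]1CCC[C@](O[Si](CC)(CC)CC)(CC=C(C)C)C(C)=C1
F2 | step 5 | rel-(1R,2R,6S,7R)-7-methyl-6-(3-methylbut-2-en-1-yl)-6-(triethylsilyloxy)-8-oxabicyclo[5.1.0]octan-2-ol (racemate; one enantiomer drawn) | O[C@@H]1CCC[C@](O[Si](CC)(CC)CC)(CC=C(C)C)[C@]2(C)O[C@H]12
F3 | step 6 | rac-(2S,3S)-3-methyl-3-(4-methylpent-3-enoyl)-2-(triethylsilyloxy)cyclohexan-1-one (racemate; one enantiomer drawn) | O=C1CCC[C@](C)(C(=O)CC=C(C)C)[C@@H]1O[Si](CC)(CC)CC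
F4 | step 9 | (4-hydroxybutyl)triphenylphosphonium bromide | [Br-].OCCCC[P+](c1ccccc1)(c1ccccc1)c1ccccc1
F5 | step 9 | 1-[(1S,2R,3Z)-3-(4-hydroxybutylidene)-1-methyl-2-(triethylsilyloxy)cyclohexyl]-4-methylpent-3-en-1-one | OCCC/C=C1/CCC[C@](C)(C(=O)CC=C(C)C)[C@@H]1O[Si](CC)(CC)CC
F6 | step 9 | 1-[(1S,2R,3Z)-3-(4-bromobutylidene)-1-methyl-2-(triethylsilyloxy)cyclohexyl]-4-methylpent-3-en-1-one | BrCCC/C=C1/CCC[C@](C)(C(=O)CC=C(C)C)[C@@H]1O[Si](CC)(CC)CC
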